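**Strategy.** Everything rests on opening ring C across O1–C2 and C3–C4. Because O1 and C4 are bound to adjacent carbons of ring A (C8a, C4a) while C2 bears the donor-substituted ring B, ring C maps back onto an ortho-quinone methide heterodiene and a vinylcatechol dienophile. A single enantioselective oxa-[4+2] cycloaddition thus closes ring C, makes both bonds and fixes C2 as S, leaving C4 as a methyl ether ready for oxidation to the ketone. The precursor is a phloroglucinaldehyde dimethyl acetal with one free phenol (the future O1) and two benzyl ethers, partnered with 3,4-bis(silyloxy)styrene. The C6 dienyl chain follows by iodination and Stille coupling.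

Key step: step 5

Remarks on the chemistry (assumptions and design choices):
- The sense of induction of the chiral acid in step 5 cannot be predicted. The catalyst antipode that gives 2S is assumed to be found in a first screen; both BINOL antipodes are available.
- Ring A passes through the key step as benzyl ethers. They are inert to the acids of steps 2 and 5. After the oxidation both are removed by hydrogenolysis without touching the ring B silyl ethers. The 5-OH/7-OH pair is then differentiated by selective 7-O-silylation (the chelated 5-OH does not react), not by a selective cleavage.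
- The side chain has ten carbons with C1″ on ring A, so C1 of (S)-citronellal must become C1″. The aldehyde is therefore dehydrated to the alkyne; a homologating alkyne synthesis would add a carbon.
- The styrene is made from 3,4-dihydroxybenzaldehyde so that free 4-vinylcatechol is never handled.

**Route**

Step 1
Reactants: 1 2,4,6-trihydroxybenzaldehyde
Product: 2 2,4-bis(benzyloxy)-6-hydroxybenzaldehyde
Conditions: BnBr (2.0 equiv), K2CO3, DMF, 0 °C to rt
Reagents that add atoms: benzyl bromide, BrCc1ccccc1
Why: Williamson ether synthesis in which the 4-OH and one of the two equivalent ortho-OH groups are benzylated, while the last ortho-OH is held in a hydrogen bond to the formyl oxygen and should stay free with two equivalents of halide.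

Step 2
Reactants: 2 2,4-bis(benzyloxy)-6-hydroxybenzaldehyde
Product: 3 3,5-bis(benzyloxy)-2-(dimethoxymethyl)phenol
Conditions: HC(OMe)3, MeOH, TsOH·H2O (2 mol%), rt; Et3N quench, no silica gel, used at once
Reagents that add atoms: trimethyl orthoformate, COC(OC)OC
Why: Acid-catalysed acetalisation driven by the orthoformate as water scavenger, with benzyl ethers inert to the acid and the labile free-phenol acetal kept basic after the quench.

Step 3
Reactants: 4 3,4-dihydroxybenzaldehyde
Product: 5 3,4-bis(tert-butyldimethylsilyloxy)benzaldehyde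
Conditions: TBSCl (2.3 equiv), imidazole, DMF, rt
Reagents that add atoms: tert-butyldimethylsilyl chloride, CC(C)(C)[Si](C)(C)Cl
Why: Imidazole-promoted silyl ether formation at both catechol hydroxyls, which leaves the aldehyde untouched.

Step 4
Reactants: 5 3,4-bis(tert-butyldimethylsilyloxy)benzaldehyde
Product: 6 3,4-bis(tert-butyldimethylsilyloxy)styrene
Conditions: Ph3PCH3Br, n-BuLi, THF, 0 °C to rt
Reagents that add atoms: methyltriphenylphosphonium bromide, C[P+](c1ccccc1)(c1ccccc1)c1ccccc1.[Br-]
Why: Wittig methylenation with the preformed non-stabilised ylide converts the aldehyde into the terminal alkene, and the aryl silyl ethers tolerate the ylide once the butyllithium is consumed.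

Step 5
Reactants: 3 3,5-bis(benzyloxy)-2-(dimethoxymethyl)phenol; 6 3,4-bis(tert-butyldimethylsilyloxy)styrene
Product: 8 (2S)-5,7-bis(benzyloxy)-2-[3,4-bis(tert-butyldimethylsilyloxy)phenyl]-4-methoxychromane (both C4 epimers), via ortho-quinone methide 7 (not isolated)
Conditions: (R)-3,3′-bis(2,4,6-triisopropylphenyl)-1,1′-binaphthyl-2,2′-diyl N-triflylphosphoramide (5 mol%; antipode as assumed above), 5 Å MS, toluene, −40 °C; 6 added slowly to 3 (1.2 equiv)
Reagents that add atoms: none
Why: Proposed new method: the chiral acid protonates an acetal oxygen of 3 and expels methanol, giving quinone methide 7 as its O-protonated (oxocarbenium) form, hydrogen-bonded through the phenol O–H to the chiral phosphoramide anion; the CH2 terminus of 6 attacks the electrophilic carbon (C3–C4 bond) while charge builds at the benzylic carbon, stabilised by the para-silyloxy group of ring B, and the phenol oxygen then captures it (O1–C2 bond). The closest known reaction types are the racemic acid-catalysed [4+2] of salicylaldehyde acetals with styrenes and the chiral-phosphoric-acid-type version with enol ethers; enantiocontrol with a plain styrene is the untested part. Ring C closes in an inverse-electron-demand oxa-[4+2] mode, asynchronous with C–C bonding ahead of C–O bonding, the six-membered ring being completed by O1 adding to the benzylic cation. C2 is controlled by the chiral counter-anion, which blocks one face of the ion pair and so decides the face of the styrene carbon to which O1 is delivered; C4 is set only relative to C2 (endo or exo approach), is expected as an epimer pair and is erased in step 6. The step needs regioselectivity (ring B at C2), which the polarity of the two partners secures, and chemoselectivity against re-ionisation of the product at C4, against which the capped 5-oxygen (no second quinone methide possible), the low temperature and the slow addition of 6 work. Both C4 epimers must belong to the 2S series, which is to be checked on ketone 9, where C2 is the only stereocentre.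

Step 6
Reactants: 8 (2S)-5,7-bis(benzyloxy)-2-[3,4-bis(tert-butyldimethylsilyloxy)phenyl]-4-methoxychromane
Product: 9 (2S)-5,7-bis(benzyloxy)-2-[3,4-bis(tert-butyldimethylsilyloxy)phenyl]chroman-4-one
Conditions: DDQ (1.5 equiv), CH2Cl2–pH 7 phosphate buffer (10:1), 0 °C
Reagents that add atoms: water, O
Why: DDQ oxidation of an electron-rich benzylic methyl ether, in which hydride abstraction at C4 (activated by its own ether oxygen and the three oxygen donors of ring A) gives an oxocarbenium ion that water converts to the ketone with loss of methanol, while C2–H and the benzyl and silyl ethers should be left, so both C4 epimers converge and C2 is untouched.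

Step 7
Reactants: 9 (2S)-5,7-bis(benzyloxy)-2-[3,4-bis(tert-butyldimethylsilyloxy)phenyl]chroman-4-one
Product: 10 (2S)-2-[3,4-bis(tert-butyldimethylsilyloxy)phenyl]-5,7-dihydroxychroman-4-one
Conditions: H2 (1 atm), Pd/C (10%), EtOAc, rt
Reagents that add atoms: none
Why: Catalytic hydrogenolysis of the two aryl benzyl ethers in a non-protic solvent, under which the aryl silyl ethers, the chelated aryl ketone and the C2 stereocentre should persist.

Step 8
Reactants: 10 (2S)-2-[3,4-bis(tert-butyldimethylsilyloxy)phenyl]-5,7-dihydroxychroman-4-one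
Product: 11 (2S)-2-[3,4-bis(tert-butyldimethylsilyloxy)phenyl]-7-(tert-butyldimethylsilyloxy)-5-hydroxychroman-4-one
Conditions: TBSCl (1.1 equiv), imidazole, CH2Cl2–DMF, 0 °C
Reagents that add atoms: tert-butyldimethylsilyl chloride, CC(C)(C)[Si](C)(C)Cl
Why: Selective silylation, since the acidic, unhindered 7-OH para to the carbonyl reacts with one equivalent of silyl chloride while the 5-OH is tied up in its hydrogen bond to C4=O.

Step 9
Reactants: 11 (2S)-2-[3,4-bis(tert-butyldimethylsilyloxy)phenyl]-7-(tert-butyldimethylsilyloxy)-5-hydroxychroman-4-one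
Product: 12 (2S)-2-[3,4-bis(tert-butyldimethylsilyloxy)phenyl]-7-(tert-butyldimethylsilyloxy)-5-hydroxy-6-iodochroman-4-one
Conditions: BnMe3N·ICl2 (1.05 equiv), CaCO3, CH2Cl2–MeOH (5:2), rt, dark
Reagents that add atoms: benzyltrimethylammonium dichloroiodate, C[N+](C)(C)Cc1ccccc1.Cl[I-]Cl
Why: Electrophilic aromatic iodination directed by the free chelated 5-OH to its only open ortho position C6, the established preference of 5-hydroxy-7-O-substituted flavonoids with this reagent, with CaCO3 taking up the HCl so that the silyl ethers survive and the less activated ring B is not attacked.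

Step 10
Reactants: 13 (S)-citronellal [(3S)-3,7-dimethyloct-6-enal]
Product: 15 (3S)-3,7-dimethyloct-6-en-1-yne, via enol nonaflate 14 (not isolated)
Conditions: C4F9SO2F (1.2 equiv), phosphazene base EtN=P(NMe2)2–N=P(NMe2)3 (2.3 equiv), DMF, −30 °C to rt
Reagents that add atoms: none
Why: One-pot enol nonaflate formation and base-induced elimination (aldehyde-to-alkyne dehydration) turns the CH2–CHO unit into C≡CH without adding a carbon, and the C3 stereocentre, which is not the carbon that is deprotonated, should keep its S configuration.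

Step 11
Reactants: 15 (3S)-3,7-dimethyloct-6-en-1-yne
Product: 16 tributyl[(1E,3S)-3,7-dimethylocta-1,6-dien-1-yl]stannane
Conditions: Bu3SnH, Pd2(dba)3 (0.5 mol%), Cy3P·HBF4 (2 mol%), iPr2NEt, CH2Cl2, 0 °C
Reagents that add atoms: tributyltin hydride, CCCC[SnH](CCCC)CCCC
Why: Palladium-catalysed hydrostannation, a syn addition of Sn–H across the terminal alkyne that places tin on the terminal carbon (bulky Cy3P ligand, branched propargylic carbon) and gives the E-alkenylstannane, under non-radical conditions that spare the trisubstituted alkene.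

Step 12
Reactants: 12 (2S)-2-[3,4-bis(tert-butyldimethylsilyloxy)phenyl]-7-(tert-butyldimethylsilyloxy)-5-hydroxy-6-iodochroman-4-one; 16 tributyl[(1E,3S)-3,7-dimethylocta-1,6-dien-1-yl]stannane
Product: 17 (2S)-2-[3,4-bis(tert-butyldimethylsilyloxy)phenyl]-7-(tert-butyldimethylsilyloxy)-6-[(1E,3S)-3,7-dimethylocta-1,6-dien-1-yl]-5-hydroxychroman-4-one
Conditions: Pd2(dba)3 (5 mol%), AsPh3 (20 mol%), CuI (10 mol%), DMF, 50 °C
Reagents that add atoms: none
Why: Stille cross-coupling (oxidative addition of the aryl iodide to zerovalent palladium, CuI-assisted transmetalation from tin with retention of the E geometry, reductive elimination) under neutral conditions that leave the free 5-OH, the silyl ethers and the base-sensitive C2 centre alone.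

Step 13
Reactants: 17 (2S)-2-[3,4-bis(tert-butyldimethylsilyloxy)phenyl]-7-(tert-butyldimethylsilyloxy)-6-[(1E,3S)-3,7-dimethylocta-1,6-dien-1-yl]-5-hydroxychroman-4-one
Product: 18 (2S)-2-(3,4-dihydroxyphenyl)-6-[(1E,3S)-3,7-dimethylocta-1,6-dien-1-yl]-5,7-dihydroxychroman-4-one (CNP0230070.1)
Conditions: HF·pyridine, pyridine, THF, 0 °C to rt
Reagents that add atoms: none
Why: Fluoride-mediated desilylation of the three aryl silyl ethers under pyridine-buffered, non-basic conditions, which avoids the base-induced ring opening to the chalcone that would racemise C2 and the strong acid that would cyclise the ortho-hydroxystyrene or the trisubstituted alkene.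

**Compound list**

1 | 2,4,6-trihydroxybenzaldehyde | O=Cc1c(O)cc(O)cc1O | starting material
2 | 2,4-bis(benzyloxy)-6-hydroxybenzaldehyde | O=Cc1c(O)cc(OCc2ccccc2)cc1OCc1ccccc1 | intermediate
3 | 3,5-bis(benzyloxy)-2-(dimethoxymethyl)phenol | COC(OC)c1c(O)cc(OCc2ccccc2)cc1OCc1ccccc1 | intermediate
4 | 3,4-dihydroxybenzaldehyde | O=Cc1ccc(O)c(O)c1 | starting material
5 | 3,4-bis(tert-butyldimethylsilyloxy)benzaldehyde | O=Cc1ccc(O[Si](C)(C)C(C)(C)C)c(O[Si](C)(C)C(C)(C)C)c1 | intermediate
6 | 3,4-bis(tert-butyldimethylsilyloxy)styrene | C=Cc1ccc(O[Si](C)(C)C(C)(C)C)c(O[Si](C)(C)C(C)(C)C)c1 | intermediate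
7 | 3,5-bis(benzyloxy)-6-(methoxymethylidene)cyclohexa-2,4-dien-1-one (C4-methoxy ortho-quinone methide, enol ether geometry undefined) | COC=C1C(=O)C=C(OCc2ccccc2)C=C1OCc1ccccc1 | intermediate (not isolated)
8 | (2S)-5,7-bis(benzyloxy)-2-[3,4-bis(tert-butyldimethylsilyloxy)phenyl]-4-methoxychromane (both C4 epimers) | COC1C[C@@H](c2ccc(O[Si](C)(C)C(C)(C)C)c(O[Si](C)(C)C(C)(C)C)c2)Oc2cc(OCc3ccccc3)cc(OCc3ccccc3)c12 | intermediate
9 | (2S)-5,7-bis(benzyloxy)-2-[3,4-bis(tert-butyldimethylsilyloxy)phenyl]chroman-4-one | O=C1C[C@@H](c2ccc(O[Si](C)(C)C(C)(C)C)c(O[Si](C)(C)C(C)(C)C)c2)Oc2cc(OCc3ccccc3)cc(OCc3ccccc3)c12 | intermediate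
10 | (2S)-2-[3,4-bis(tert-butyldimethylsilyloxy)phenyl]-5,7-dihydroxychroman-4-one | O=C1C[C@@H](c2ccc(O[Si](C)(C)C(C)(C)C)c(O[Si](C)(C)C(C)(C)C)c2)Oc2cc(O)cc(O)c12 | intermediate
11 | (2S)-2-[3,4-bis(tert-butyldimethylsilyloxy)phenyl]-7-(tert-butyldimethylsilyloxy)-5-hydroxychroman-4-one | O=C1C[C@@H](c2ccc(O[Si](C)(C)C(C)(C)C)c(O[Si](C)(C)C(C)(C)C)c2)Oc2cc(O[Si](C)(C)C(C)(C)C)cc(O)c12 | intermediate
12 | (2S)-2-[3,4-bis(tert-butyldimethylsilyloxy)phenyl]-7-(tert-butyldimethylsilyloxy)-5-hydroxy-6-iodochroman-4-one | O=C1C[C@@H](c2ccc(O[Si](C)(C)C(C)(C)C)c(O[Si](C)(C)C(C)(C)C)c2)Oc2cc(O[Si](C)(C)C(C)(C)C)c(I)c(O)c12 | intermediate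
13 | (S)-citronellal, (3S)-3,7-dimethyloct-6-enal | CC(C)=CCC[C@H](C)CC=O | starting material
14 | (3S)-3,7-dimethylocta-1,6-dien-1-yl nonafluorobutane-1-sulfonate (E/Z mixture) | CC(C)=CCC[C@H](C)C=COS(=O)(=O)C(F)(F)C(F)(F)C(F)(F)C(F)(F)F | intermediate (not isolated)
15 | (3S)-3,7-dimethyloct-6-en-1-yne | CC(C)=CCC[C@H](C)C#C | intermediate
16 | tributyl[(1E,3S)-3,7-dimethylocta-1,6-dien-1-yl]stannane | CC(C)=CCC[C@H](C)/C=C/[Sn](CCCC)(CCCC)CCCC | intermediate
17 | (2S)-2-[3,4-bis(tert-butyldimethylsilyloxy)phenyl]-7-(tert-butyldimethylsilyloxy)-6-[(1E,3S)-3,7-dimethylocta-1,6-dien-1-yl]-5-hydroxychroman-4-one | CC(C)=CCC[C@H](C)/C=C/c1c(O[Si](C)(C)C(C)(C)C)cc2c(c1O)C(=O)C[C@@H](c1ccc(O[Si](C)(C)C(C)(C)C)c(O[Si](C)(C)C(C)(C)C)c1)O2 | intermediate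
18 | (2S)-2-(3,4-dihydroxyphenyl)-6-[(1E,3S)-3,7-dimethylocta-1,6-dien-1-yl]-5,7-dihydroxychroman-4-one | CC(C)=CCC[C@H](C)/C=C/c1c(O)cc2c(c1O)C(=O)C[C@@H](c1ccc(O)c(O)c1)O2 | target

**Step count and risks**

Total step count: 13 (ring A branch 2, ring B branch 2, key step 1, steps 6 to 9, side chain 2, coupling and deprotection 2).
Longest linear sequence: 9 steps (steps 1, 2, 5, 6, 7, 8, 9, 12, 13).

Steps most likely to fail:

1. Step 5 (proposed new method). The chiral anion may fail to discriminate the two faces during the C–C and C–O bond-forming events, so that C2 forms with low enantiomeric excess, and the acid may re-ionise the product at C4. The fallback uses known chemistry and moves stereocontrol from catalysis to resolution. Setting out from 3 and 6, the cycloaddition is run with an achiral acid, diphenyl phosphate (PhO)2P(O)OH (10 mol%) in CH2Cl2 at −20 °C, which is the established racemic form of this reaction. This should give racemic 5,7-bis(benzyloxy)-2-[3,4-bis(tert-butyldimethylsilyloxy)phenyl]-4-methoxychromane F1. DDQ oxidation as in step 6 should then give racemic 5,7-bis(benzyloxy)-2-[3,4-bis(tert-butyldimethylsilyloxy)phenyl]chroman-4-one F2. Its enantiomers are separated by preparative HPLC on a cellulose tris(3,5-dimethylphenylcarbamate) phase; the (2S) enantiomer is 9, where the route is rejoined.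

2. Step 2. The electron-rich free-phenol acetal may revert to the aldehyde, or lose methanol to the quinone methide and oligomerise, while acid is still present or during isolation. The fallback sets out from 2. The chelated phenol is first acetylated (Ac2O, Et3N, DMAP, CH2Cl2) to 3,5-bis(benzyloxy)-2-formylphenyl acetate F3, whose aldehyde is no longer deactivated by the hydrogen bond. It is acetalised (HC(OMe)3, pyridinium p-toluenesulfonate) to 3,5-bis(benzyloxy)-2-(dimethoxymethyl)phenyl acetate F4, an acetal that cannot form a quinone methide. Methanolysis of the acetate with K2CO3 in MeOH at 0 °C and a work-up at pH 7 to 8 then releases the phenol without the free-phenol acetal ever meeting acid. The route is rejoined at 3.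

3. Step 12. Transmetalation from tin to the arylpalladium iodide flanked by OH and a silyloxy group may be slow, so that protodeiodination and homocoupling of the stannane take over. The fallback sets out from 15. Hydroboration with pinacolborane (Cp2Zr(H)Cl cat., Et3N, 40 °C) should give 2-[(1E,3S)-3,7-dimethylocta-1,6-dien-1-yl]-4,4,5,5-tetramethyl-1,3,2-dioxaborolane F5. This is joined to 12 by Suzuki–Miyaura coupling (Pd(OAc)2, 2-dicyclohexylphosphino-2′,6′-dimethoxybiphenyl, K3PO4, toluene–H2O, 40 °C), a catalyst system suited to doubly ortho-substituted aryl halides. The route is rejoined at 17; any 7-O-desilylated material formed under the base is carried into step 13 as well.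

**Further compounds**

F1 | step 5 | racemic 5,7-bis(benzyloxy)-2-[3,4-bis(tert-butyldimethylsilyloxy)phenyl]-4-methoxychromane | COC1CC(c2ccc(O[Si](C)(C)C(C)(C)C)c(O[Si](C)(C)C(C)(C)C)c2)Oc2cc(OCc3ccccc3)cc(OCc3ccccc3)c12
F2 | step 5 | racemic 5,7-bis(benzyloxy)-2-[3,4-bis(tert-butyldimethylsilyloxy)phenyl]chroman-4-one | O=C1CC(c2ccc(O[Si](C)(C)C(C)(C)C)c(O[Si](C)(C)C(C)(C)C)c2)Oc2cc(OCc3ccccc3)cc(OCc3ccccc3)c12
F3 | step 2 | 3,5-bis(benzyloxy)-2-formylphenyl acetate | CC(=O)Oc1cc(OCc2ccccc2)cc(OCc2ccccc2)c1C=O
F4 | step 2 | 3,5-bis(benzyloxy)-2-(dimethoxymethyl)phenyl acetate | COC(OC)c1c(OC(C)=O)cc(OCc2ccccc2)cc1OCc1ccccc1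
F5 | step 12 | 2-[(1E,3S)-3,7-dimethylocta-1,6-dien-1-yl]-4,4,5,5-tetramethyl-1,3,2-dioxaborolane | CC(C)=CCC[C@H](C)/C=C/B1OC(C)(C)C(C)(C)O1
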